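## Retrosynthetic overview

1. The target is cut at the ester into a trienone alcohol (decalin core) and (2E,4E,6S)-6-methylocta-2,4-dienoic acid; the acid comes from one cross-metathesis of (S)-3-methylpent-1-ene with penta-2,4-dienoic acid.
2. In the core alcohol, the C7 isopropylidene comes from an acetone aldol/dehydration, C1=C2 from quinone dehydrogenation of the enone, and the C3 alcohol from hydride reduction of a 3-ketone steered by the axial C5 methyl.
3. The bicyclic 3,8-dione (both methyl stereocentres in place) comes from the key step: a one-carbon ring expansion of a cyclopentanol into the six-membered ring A ketone, by 1,2-shift of the quaternary carbon onto a CH–CH3 unit (hydro-semipinacol of a 1-vinyl carbinol).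
4. The vinyl carbinol comes from vinyl addition to (S)-Hajos–Parrish ketone, itself from the proline aldol of the triketone made from 2-methylcyclopentane-1,3-dione and methyl vinyl ketone.
5. Ring order: the five-membered ring is bought, ring B (cyclohexenone) is annulated onto it, then ring A is made by expanding the five-membered ring.

Assumption: (S)-3-methylpent-1-ene and (2E)-penta-2,4-dienoic acid are bought as such; core locants in the explanations are C3 (oxygen), C4/C5 (methyls), C7 (isopropylidene), C8 (ketone), C9=C10 and C1=C2 (ring alkenes).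

## Route

Step 1
Reactants: 1 2-methylcyclopentane-1,3-dione; 2 but-3-en-2-one (methyl vinyl ketone)
Product: 3 2-methyl-2-(3-oxobutyl)cyclopentane-1,3-dione
Conditions: H2O, AcOH (cat.), 70 °C
Reagents that add atoms: none
Why: Michael addition of the acidic 1,3-dione to the enone in water gives the prochiral triketone cleanly; no stereocentre is formed yet.

Step 2
Reactants: 3 2-methyl-2-(3-oxobutyl)cyclopentane-1,3-dione
Product: 5 (7aS)-7a-methyl-2,3,7,7a-tetrahydro-1H-indene-1,5(6H)-dione [(S)-Hajos–Parrish ketone], via Hajos ketol 4 (not isolated)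
Conditions: L-proline (3 mol%), DMF, 16 °C, 40 h; then H2SO4 (cat.), DMF, 95 °C; recrystallise
Reagents that add atoms: none
Why: Hajos–Parrish reaction (proline enamine intramolecular aldol, then acid dehydration); the enamine of the methyl ketone attacks one of the two enantiotopic ring carbonyls through the carboxylic-acid-bridged chair transition state, which fixes the (S) quaternary carbon (future C5) and closes ring B.

Step 3
Reactants: 5 (7aS)-7a-methyl-2,3,7,7a-tetrahydro-1H-indene-1,5(6H)-dione
Product: 6 (1R,7aS)-1-ethenyl-1-hydroxy-7a-methyl-1,2,3,6,7,7a-hexahydro-5H-inden-5-one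
Conditions: CH2=CHMgBr (1.1 equiv), CeCl3 (1.2 equiv), THF, −78 °C; then H2O
Reagents that add atoms: vinylmagnesium bromide, C=C[Mg]Br
Why: Organocerium 1,2-addition goes to the non-conjugated cyclopentanone ahead of the deactivated enone carbonyl (the selectivity seen in borohydride and Wittig reactions of this diketone), from the face opposite the angular methyl; this carbinol centre is erased in step 4, so either epimer serves.

Step 4
Reactants: 6 (1R,7aS)-1-ethenyl-1-hydroxy-7a-methyl-1,2,3,6,7,7a-hexahydro-5H-inden-5-one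
Product: 7 (1R,8aR)-1,8a-dimethyl-3,4,8,8a-tetrahydronaphthalene-2,6(1H,7H)-dione
Conditions: Co(salen) (5 mol%, divalent cobalt; salen = N,N'-bis(3,5-di-tert-butylsalicylidene)ethane-1,2-diamine dianion), N-fluoro-2,4,6-trimethylpyridinium tetrafluoroborate (1.3 equiv), PhSiH3 (1.2 equiv), PhCF3, 0 °C to rt; then DBU (0.2 equiv), rt
Reagents that add atoms: none
Why: Proposed new method: a cobalt-hydride hydrogen-atom-transfer/radical–polar-crossover "hydro-semipinacol" ring expansion of an unstrained 1-vinylcyclopentanol — the cobalt hydride (trivalent cobalt, from Co(salen), the N–F oxidant and PhSiH3) delivers H• to the terminal CH2, the secondary radical is captured and oxidised to an electrophilic alkylcobalt (tetravalent cobalt), and the neighbouring carbinol expels it in a 1,2-shift; the rotamer with the bulky cobalt anti to the quaternary ring carbon aligns that carbon (also the better cation-stabilising migrator, as in steroid D-homoannulation of 17-hydroxy-20-sulfonates) to migrate with retention, so the cyclopentanol becomes the six-membered ring A 3-ketone with the new C4–C5 bond; the C4 methyl sits next to the small OH during the shift and is equatorial (cis to the C5 methyl, 4R) after DBU equilibration, while hydrogen-atom transfer to the electron-poor trisubstituted enone is much slower; closest known reaction type: Co(salen)-catalysed radical–polar-crossover semipinacol rearrangement of tertiary allylic alcohols bearing 1,1-disubstituted alkenes or strained rings, and Mukaiyama-type hydrofunctionalisation of monosubstituted alkenes.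

Step 5
Reactants: 7 (1R,8aR)-1,8a-dimethyl-3,4,8,8a-tetrahydronaphthalene-2,6(1H,7H)-dione
Product: 8 (4aR,5R,6S)-6-hydroxy-4a,5-dimethyl-4,4a,5,6,7,8-hexahydronaphthalen-2(3H)-one
Conditions: LiBH(s-Bu)3 (1.05 equiv), THF, −78 °C; then H2O
Reagents that add atoms: none
Why: Bulky trialkylborohydride reduction takes the saturated ketone ahead of the β,β-disubstituted enone and attacks the face opposite the axial C5 methyl (equatorial attack, as in 6-keto and 11-keto steroid reductions), giving the axial (S) alcohol cis to both methyls.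

Step 6
Reactants: 8 (4aR,5R,6S)-6-hydroxy-4a,5-dimethyl-4,4a,5,6,7,8-hexahydronaphthalen-2(3H)-one
Product: 9 (4aR,5R,6S)-6-hydroxy-4a,5-dimethyl-4,4a,5,6-tetrahydronaphthalen-2(3H)-one
Conditions: chloranil (1.5 equiv), t-BuOH, reflux
Reagents that add atoms: none
Why: Quinone dehydrogenation of an enone through its extended dienol (the steroid 4-en-3-one to 4,6-dien-3-one reaction); C5 is quaternary, so the only dienol runs to C1 and hydride loss from C2 gives the linear dienone without touching a stereocentre.

Step 7
Reactants: 9 (4aR,5R,6S)-6-hydroxy-4a,5-dimethyl-4,4a,5,6-tetrahydronaphthalen-2(3H)-one; 10 acetone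
Product: 11 (4aR,5R,6S)-6-hydroxy-3-(2-hydroxypropan-2-yl)-4a,5-dimethyl-4,4a,5,6-tetrahydronaphthalen-2(3H)-one (mixture at C3 of this name)
Conditions: LiN(iPr)2 (2.2 equiv), THF, −78 °C; ZnCl2 (1.1 equiv); acetone 10 (5 equiv), −78 to −40 °C; then H2O
Reagents that add atoms: none
Why: Directed aldol addition — the alkoxide forms first and blocks deprotonation at C3, the second equivalent makes the kinetic α'-enolate at C7, and the zinc enolate adds to acetone; the new C7 centre is removed in step 8.

Step 8
Reactants: 11 (4aR,5R,6S)-6-hydroxy-3-(2-hydroxypropan-2-yl)-4a,5-dimethyl-4,4a,5,6-tetrahydronaphthalen-2(3H)-one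
Product: 12 (4aR,5R,6S)-6-hydroxy-4a,5-dimethyl-3-(propan-2-ylidene)-4,4a,5,6-tetrahydronaphthalen-2(3H)-one
Conditions: TsOH·H2O (10 mol%), toluene, 60 °C
Reagents that add atoms: none
Why: Acid-catalysed dehydration of the tertiary β-hydroxy ketone, with equilibration of any isopropenyl isomer to the conjugated isopropylidene (as petasol goes to isopetasol); the secondary allylic alcohol does not ionise because its cation would be conjugated to the electron-poor dienone.

Step 9
Reactants: 13 (S)-3-methylpent-1-ene; 14 (2E)-penta-2,4-dienoic acid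
Product: 15 (2E,4E,6S)-6-methylocta-2,4-dienoic acid
Conditions: second-generation Hoveyda–Grubbs catalyst (C31H38Cl2N2ORu, 5 mol%), 1,4-benzoquinone (10 mol%), 13 (3 equiv), CH2Cl2, 40 °C, sealed vessel
Reagents that add atoms: none
Why: Olefin cross-metathesis occurs only at the terminal, more electron-rich double bond of the dienoic acid and gives the E alkene under thermodynamic control; the allylic stereocentre comes from the purchased alkene, and benzoquinone suppresses ruthenium-hydride isomerisation.

Step 10
Reactants: 12 (4aR,5R,6S)-6-hydroxy-4a,5-dimethyl-3-(propan-2-ylidene)-4,4a,5,6-tetrahydronaphthalen-2(3H)-one; 15 (2E,4E,6S)-6-methylocta-2,4-dienoic acid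
Product: 16 (1R,2S,8aR)-1,8a-dimethyl-6-oxo-7-(propan-2-ylidene)-1,2,6,7,8,8a-hexahydronaphthalen-2-yl (2E,4E,6S)-6-methylocta-2,4-dienoate
Conditions: DCC (1.3 equiv), DMAP (0.2 equiv), CH2Cl2, 0 °C to rt
Reagents that add atoms: none
Why: Steglich esterification acylates the alcohol oxygen, so C3 keeps its configuration, and the mild conditions leave the dienone, the E,E-diene and the remote stereocentre alone.

## Compound list

1 | 2-methylcyclopentane-1,3-dione | CC1C(=O)CCC1=O | starting material
2 | but-3-en-2-one (methyl vinyl ketone) | CC(=O)C=C | starting material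
3 | 2-methyl-2-(3-oxobutyl)cyclopentane-1,3-dione | CC(=O)CCC1(C)C(=O)CCC1=O | intermediate
4 | (3aS,7aS)-3a-hydroxy-7a-methylhexahydro-1H-indene-1,5(4H)-dione (Hajos ketol) | O=C1CC[C@]2(C)C(=O)CC[C@]2(O)C1 | intermediate
5 | (7aS)-7a-methyl-2,3,7,7a-tetrahydro-1H-indene-1,5(6H)-dione | O=C1CC[C@]2(C)C(=O)CCC2=C1 | intermediate
6 | (1R,7aS)-1-ethenyl-1-hydroxy-7a-methyl-1,2,3,6,7,7a-hexahydro-5H-inden-5-one | O=C1CC[C@]2(C)[C@](O)(C=C)CCC2=C1 | intermediate
7 | (1R,8aR)-1,8a-dimethyl-3,4,8,8a-tetrahydronaphthalene-2,6(1H,7H)-dione | O=C1CCC2=CC(=O)CC[C@]2(C)[C@H]1C | intermediate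
8 | (4aR,5R,6S)-6-hydroxy-4a,5-dimethyl-4,4a,5,6,7,8-hexahydronaphthalen-2(3H)-one | O[C@H]1CCC2=CC(=O)CC[C@]2(C)[C@H]1C | intermediate
9 | (4aR,5R,6S)-6-hydroxy-4a,5-dimethyl-4,4a,5,6-tetrahydronaphthalen-2(3H)-one | O[C@H]1C=CC2=CC(=O)CC[C@]2(C)[C@H]1C | intermediate
10 | acetone | CC(C)=O | starting material
11 | (4aR,5R,6S)-6-hydroxy-3-(2-hydroxypropan-2-yl)-4a,5-dimethyl-4,4a,5,6-tetrahydronaphthalen-2(3H)-one | O[C@H]1C=CC2=CC(=O)C(C(C)(C)O)C[C@]2(C)[C@H]1C | intermediate
12 | (4aR,5R,6S)-6-hydroxy-4a,5-dimethyl-3-(propan-2-ylidene)-4,4a,5,6-tetrahydronaphthalen-2(3H)-one | O[C@H]1C=CC2=CC(=O)C(=C(C)C)C[C@]2(C)[C@H]1C | intermediate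
13 | (S)-3-methylpent-1-ene | CC[C@H](C)C=C | starting material
14 | (2E)-penta-2,4-dienoic acid | OC(=O)/C=C/C=C | starting material
15 | (2E,4E,6S)-6-methylocta-2,4-dienoic acid | CC[C@H](C)/C=C/C=C/C(=O)O | intermediate
16 | (1R,2S,8aR)-1,8a-dimethyl-6-oxo-7-(propan-2-ylidene)-1,2,6,7,8,8a-hexahydronaphthalen-2-yl (2E,4E,6S)-6-methylocta-2,4-dienoate | CC[C@H](C)/C=C/C=C/C(=O)O[C@H]1C=CC2=CC(=O)C(=C(C)C)C[C@]2(C)[C@H]1C | target

## Step count and risks

Total step count: 10. Longest linear sequence: 9 (steps 1–8, then step 10).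

Three steps most likely to fail:

**Step 4 (the proposed new ring expansion).** The alkylcobalt could close to an epoxide, or the CH2 ring carbon could migrate instead of the quaternary one. The fallback uses known chemistry, sets out from 6 and comes back at 7. Mukaiyama hydration of the vinyl group (Co(acac)2 cat., O2, PhSiH3, THF/iPrOH) gives the diol (1S,7aS)-1-hydroxy-1-(1-hydroxyethyl)-7a-methyl-1,2,3,6,7,7a-hexahydro-5H-inden-5-one F3. MsCl/Et3N (CH2Cl2, −20 °C) sulfonates only the secondary hydroxyl to give 1-[(1S,7aS)-1-hydroxy-7a-methyl-5-oxo-2,3,5,6,7,7a-hexahydro-1H-inden-1-yl]ethyl methanesulfonate F4. Et3Al (CH2Cl2, −78 °C) then triggers the pinacol-type ring expansion of the 2-hydroxy sulfonate, in which the quaternary carbon anti to the leaving group migrates (the steroid D-homoannulation precedent); brief DBU equilibration gives 7.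

**Step 3 (chemoselective vinyl addition).** The organometallic may also attack the enone carbonyl. The fallback sets out from 5 and comes back at 6. HC(OEt)3/TsOH (EtOH, rt) masks the enone as its ethyl dienol ether (7aS)-5-ethoxy-7a-methyl-2,6,7,7a-tetrahydro-1H-inden-1-one F1, leaving the hindered cyclopentanone free (the steroid 3-enol ether/17-ketone tactic). CH2=CHMgBr/CeCl3 (THF, −78 °C) then adds to the only remaining ketone to give (1R,7aS)-1-ethenyl-5-ethoxy-7a-methyl-2,6,7,7a-tetrahydro-1H-inden-1-ol F2, and 0.1 M HCl in THF at 0 °C releases the enone to give 6.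

**Step 6 (direct dehydrogenation next to the carbinol).** Hydride loss from C2 is slowed by the neighbouring C–O bond, and some cross-conjugated dienone may form. The fallback sets out from 8 and comes back at 9. TBSOTf/Et3N (CH2Cl2, 0 °C) silylates the alcohol and converts the enone into its extended silyl dienol ether (1R,2S,8aR)-2,6-bis[(tert-butyldimethylsilyl)oxy]-1,8a-dimethyl-1,2,3,7,8,8a-hexahydronaphthalene F5. DDQ (1.1 equiv, 2,6-lutidine, CH2Cl2, 0 °C, aqueous work-up) oxidises this electron-rich diene to the linear dienone (4aR,5R,6S)-6-[(tert-butyldimethylsilyl)oxy]-4a,5-dimethyl-4,4a,5,6-tetrahydronaphthalen-2(3H)-one F6, and HF·pyridine in THF removes the silyl ether to give 9.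

## Further compounds

F1 | step 3 | (7aS)-5-ethoxy-7a-methyl-2,6,7,7a-tetrahydro-1H-inden-1-one | CCOC1=CC2=CCC(=O)[C@@]2(C)CC1
F2 | step 3 | (1R,7aS)-1-ethenyl-5-ethoxy-7a-methyl-2,6,7,7a-tetrahydro-1H-inden-1-ol | CCOC1=CC2=CC[C@@](O)(C=C)[C@@]2(C)CC1
F3 | step 4 | (1S,7aS)-1-hydroxy-1-(1-hydroxyethyl)-7a-methyl-1,2,3,6,7,7a-hexahydro-5H-inden-5-one | O=C1CC[C@]2(C)[C@](O)(C(C)O)CCC2=C1
F4 | step 4 | 1-[(1S,7aS)-1-hydroxy-7a-methyl-5-oxo-2,3,5,6,7,7a-hexahydro-1H-inden-1-yl]ethyl methanesulfonate | O=C1CC[C@]2(C)[C@](O)(C(C)OS(C)(=O)=O)CCC2=C1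
F5 | step 6 | (1R,2S,8aR)-2,6-bis[(tert-butyldimethylsilyl)oxy]-1,8a-dimethyl-1,2,3,7,8,8a-hexahydronaphthalene | CC(C)(C)[Si](C)(C)O[C@H]1CC=C2C=C(O[Si](C)(C)C(C)(C)C)CC[C@]2(C)[C@H]1C
F6 | step 6 | (4aR,5R,6S)-6-[(tert-butyldimethylsilyl)oxy]-4a,5-dimethyl-4,4a,5,6-tetrahydronaphthalen-2(3H)-one | CC(C)(C)[Si](C)(C)O[C@H]1C=CC2=CC(=O)CC[C@]2(C)[C@H]1C
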